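**Retrosynthetic overview**
1. End game: the butenolide (C13–C16) is attached last by Negishi coupling of a C12 alkylzinc with 3-bromofuran-2(5H)-one; the C4 quaternary centre comes from α-face methylation of the C19 tert-butyl ester enolate; one acidolysis frees acid and alcohol.
2. Core: thermal intramolecular Diels–Alder reaction of acyclic triene 14 (diene C2=C3–C4(CO2t-Bu)=C5, dienophile C1=C10(CH3)) forms C1–C2 and C5–C10 and sets C5 and the quaternary C10.
3. Enabling feature: ring A carries the C19 carboxyl on C4, so a C3=C4 enoate is the retron of a 2-alkoxycarbonyl diene; C10 bears only CH3 besides ring bonds (an isopropenyl dienophile); C6–C9 of ring B is a four-carbon tether whose C8/C9 stereocentres steer the cyclisation.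
4. Triene: 2-alkynoate, then syn-hydrostannation/iodination, then Stille vinylation; the C8–C9 bond, both its stereocentres and the isopropenyl group come from an enantioselective boron-enolate Ireland–Claisen rearrangement.
5. Ring order: rings A and B together (step 10, ring A as cycloaddition ring, ring B from the tether); the butenolide ring enters preformed (step 15).

Key step: step 10

Remark on naming: labdane numbering is used for all intermediates (C1–C10 decalin, C11/C12 side chain, C13–C16 butenolide, C17 on C8, C18/C19 on C4, C20 on C10).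
Assumption: the (S,S)-diazaborolidine controller in step 4 is taken to deliver the (2R,3S)-acid; if a trial run shows the opposite sense, the (R,R)-controller is used with no other change.

**Route**

Step 1
Reactants: 1 3-[(tert-butyldimethylsilyl)oxy]propanal
Product: 2 ethyl (2E)-5-[(tert-butyldimethylsilyl)oxy]-2-methylpent-2-enoate
Conditions: Ph3P=C(CH3)CO2Et, CH2Cl2, rt
Reagents that add atoms: ethyl 2-(triphenylphosphoranylidene)propanoate, CCOC(=O)C(C)=P(c1ccccc1)(c1ccccc1)c1ccccc1
Why: Wittig olefination with a stabilised α-methyl ylide should give the E-trisubstituted enoate and is mild enough not to eliminate the β-silyloxy aldehyde.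

Step 2
Reactants: 2 ethyl (2E)-5-[(tert-butyldimethylsilyl)oxy]-2-methylpent-2-enoate
Product: 3 (2E)-5-[(tert-butyldimethylsilyl)oxy]-2-methylpent-2-en-1-ol
Conditions: i-Bu2AlH (2.2 equiv), CH2Cl2, −78 °C
Reagents that add atoms: none
Why: 1,2-reduction of the unsaturated ester by i-Bu2AlH gives the E-allylic alcohol without touching alkene geometry or silyl ether.

Step 3
Reactants: 3 (2E)-5-[(tert-butyldimethylsilyl)oxy]-2-methylpent-2-en-1-ol; 4 hex-5-ynoic acid
Product: 5 (2E)-5-[(tert-butyldimethylsilyl)oxy]-2-methylpent-2-en-1-yl hex-5-ynoate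
Conditions: DCC, DMAP (cat.), CH2Cl2, 0 °C → rt
Reagents that add atoms: none
Why: Steglich esterification joins the two pieces under neutral conditions that leave the terminal alkyne and the silyl ether alone.

Step 4
Reactants: 5 (2E)-5-[(tert-butyldimethylsilyl)oxy]-2-methylpent-2-en-1-yl hex-5-ynoate
Product: 8 (2R,3S)-2-(but-3-yn-1-yl)-3-{2-[(tert-butyldimethylsilyl)oxy]ethyl}-4-methylpent-4-enoic acid, via boron ketene acetal 6 (not isolated), via acyloxyborane 7 (not isolated)
Conditions: (4S,5S)-2-bromo-1,3-bis{[3,5-bis(trifluoromethyl)phenyl]sulfonyl}-4,5-diphenyl-1,3,2-diazaborolidine [from the (S,S)-bis-sulfonamide and BBr3, CH2Cl2, rt, evaporate], Et3N, PhMe–hexane, −78 °C; then −20 → 4 °C, 2–4 d; aqueous work-up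
Reagents that add atoms: none
Why: Soft enolisation by the chiral B-bromodiazaborolidine and Et3N in a non-polar medium should give the E(O)-boron ketene acetal, whose [3,3] shift through a chair with the E-trisubstituted allyl unit sets C8 and C9 anti under reagent control (enantioselective Ireland–Claisen rearrangement) and creates the isopropenyl group; the amine-buffered sulfonamidoborane is expected to be too weak an electrophile to bromoborate the alkyne.

Step 5
Reactants: 8 (2R,3S)-2-(but-3-yn-1-yl)-3-{2-[(tert-butyldimethylsilyl)oxy]ethyl}-4-methylpent-4-enoic acid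
Product: 9 (2R,3S)-2-(but-3-yn-1-yl)-3-{2-[(tert-butyldimethylsilyl)oxy]ethyl}-4-methylpent-4-en-1-ol
Conditions: LiAlH4, THF, 0 °C → rt
Reagents that add atoms: none
Why: LiAlH4 reduces the carboxylic acid to the C17 primary alcohol while the isolated alkyne, the alkene and the silyl ether are inert.

Step 6
Reactants: 9 (2R,3S)-2-(but-3-yn-1-yl)-3-{2-[(tert-butyldimethylsilyl)oxy]ethyl}-4-methylpent-4-en-1-ol
Product: 10 1-({[(2R,3S)-2-(but-3-yn-1-yl)-3-{2-[(tert-butyldimethylsilyl)oxy]ethyl}-4-methylpent-4-en-1-yl]oxy}methyl)-4-methoxybenzene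
Conditions: NaH (1.1 equiv), 4-MeOC6H4CH2Cl, n-Bu4NI (cat.), THF–DMF, 0 °C → rt
Reagents that add atoms: 4-methoxybenzyl chloride, COc1ccc(CCl)cc1
Why: Williamson etherification gives the PMB ether, chosen because it survives every later step and is cleaved together with the tert-butyl ester at the end.

Step 7
Reactants: 10 PMB ether of 9
Product: 11 tert-butyl (6R,7S)-7-{2-[(tert-butyldimethylsilyl)oxy]ethyl}-6-{[(4-methoxybenzyl)oxy]methyl}-8-methylnon-8-en-2-ynoate
Conditions: n-BuLi (1.05 equiv), THF, −78 °C; Boc2O, −78 → 0 °C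
Reagents that add atoms: di-tert-butyl dicarbonate, CC(C)(C)OC(=O)OC(=O)OC(C)(C)C
Why: C-acylation of the lithium acetylide with Boc2O installs C19 as a tert-butyl ester that needs no saponification later.

Step 8
Reactants: 11 tert-butyl ynoate
Product: 13 tert-butyl (2E,6R,7S)-7-{2-[(tert-butyldimethylsilyl)oxy]ethyl}-2-iodo-6-{[(4-methoxybenzyl)oxy]methyl}-8-methylnona-2,8-dienoate, via vinylstannane 12 (not isolated)
Conditions: n-Bu3SnH, Pd(PPh3)4 (2 mol %), THF, 0 °C → rt; then I2, CH2Cl2, 0 °C
Reagents that add atoms: iodine, II; tributyltin hydride, CCCC[SnH](CCCC)CCCC (tin in 12 only)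
Why: Palladium-catalysed syn-hydrostannation of the 2-alkynoate puts tin α to the ester and H on C5, and iododestannylation with retention gives the α-iodoenoate whose ester is cis to the C6 chain, the geometry the diene needs.

Step 9
Reactants: 13 α-iodoenoate
Product: 14 tert-butyl (2Z,6R,7S)-2-ethenyl-7-{2-[(tert-butyldimethylsilyl)oxy]ethyl}-6-{[(4-methoxybenzyl)oxy]methyl}-8-methylnona-2,8-dienoate
Conditions: n-Bu3SnCH=CH2, Pd2(dba)3 (2.5 mol %), AsPh3, CuI, DMF, rt → 40 °C; product kept cold over BHT and used at once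
Reagents that add atoms: tributyl(vinyl)stannane, C=C[Sn](CCCC)(CCCC)CCCC
Why: Copper-assisted Stille coupling proceeds with retention, so the vinyl group ends up trans to the tether and the 2-alkoxycarbonyl diene is formed at a temperature below that of cyclisation.

Step 10
Reactants: 14 triene
Product: 15 tert-butyl (5R,8R,9S,10R)-12-[(tert-butyldimethylsilyl)oxy]-17-[(4-methoxybenzyl)oxy]-13,14,15,16,18-pentanorlabd-3-en-19-oate
Conditions: PhMe (0.005 M), BHT (cat.), 155–165 °C, sealed tube, 24–48 h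
Reagents that add atoms: none
Why: A concerted thermal [4+2] cycloaddition (intramolecular Diels–Alder reaction) joins the diene C2=C3–C4(CO2t-Bu)=C5 to the 1,1-disubstituted alkene C1=C10, forming C1–C2 and C5–C10 and leaving the C3=C4 enoate. The closest known reaction type is the thermal cyclisation of unactivated 1,7,9-decatrienes, including ones with an isopropenyl dienophile and ones with a directing substituent on the internal diene carbon next to the tether. Ring A is the cycloaddition ring and ring B is closed from the four-carbon tether C6–C9 by the C5–C10 bond, the fused (not bridged) mode being enforced by tether length. C10 and C5 are set by the chair-like tether, which carries the C8 CH2OPMB and C9 CH2CH2OTBS groups equatorial and so exposes one face of each π-system. The step needs trans over cis ring fusion: the trans transition state (tether exo, C10 methyl under the diene) should win because the cis one must fold the branched C9 beneath C4 and its bulky ester, which also presses on the C6 hydrogens. The C5=C4 geometry from steps 8–9 allows the s-cis diene and excludes a 1,5-hydrogen shift, and dilution with BHT should suppress diene dimerisation.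

Step 11
Reactants: 15 Diels–Alder adduct
Product: 16 tert-butyl 12-[(tert-butyldimethylsilyl)oxy]-17-[(4-methoxybenzyl)oxy]-13,14,15,16,18-pentanorlabdan-19-oate (5α-H, 8β-H, 9α-H, 10β-CH3; mixture of C4 epimers)
Conditions: H2 (1 atm), [Ir(cod)(PCy3)(py)]PF6 (5 mol %), CH2Cl2, rt
Reagents that add atoms: none
Why: Homogeneous iridium-catalysed hydrogenation saturates the hindered trisubstituted C3=C4 enoate without hydrogenolysis of the PMB ether, and the C4 configuration formed is irrelevant because C4 is planarised again in step 12.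

Step 12
Reactants: 16 saturated ester
Product: 17 tert-butyl (4S,5R,8R,9S,10R)-12-[(tert-butyldimethylsilyl)oxy]-17-[(4-methoxybenzyl)oxy]-13,14,15,16-tetranorlabdan-19-oate
Conditions: LiN(i-Pr)2, THF–DMPU, −78 → −20 °C; CH3I, −78 → 0 °C
Reagents that add atoms: iodomethane, CI
Why: In the alkylation of the exocyclic C4 ester enolate, iodomethane approaches the α (equatorial) face away from the axial C10 methyl, so CH3 becomes 4α and the ester 4β (C19), the known sense for 10-methyl-trans-decalin-4-carboxylate enolates.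

Step 13
Reactants: 17 methylated ester
Product: 18 tert-butyl (4S,5R,8R,9S,10R)-12-hydroxy-17-[(4-methoxybenzyl)oxy]-13,14,15,16-tetranorlabdan-19-oate
Conditions: n-Bu4NF, THF, 0 °C → rt
Reagents that add atoms: none
Why: Fluoride cleaves the primary silyl ether selectively, PMB ether and tert-butyl ester being inert to it.

Step 14
Reactants: 18 primary alcohol
Product: 19 tert-butyl (4S,5R,8R,9S,10R)-12-iodo-17-[(4-methoxybenzyl)oxy]-13,14,15,16-tetranorlabdan-19-oate
Conditions: PPh3, I2, imidazole, CH2Cl2, 0 °C → rt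
Reagents that add atoms: iodine, II
Why: Appel-type iodination converts the unhindered primary alcohol into the iodide without effect on ester or PMB ether.

Step 15
Reactants: 19 primary iodide; 20 3-bromofuran-2(5H)-one
Product: 22 tert-butyl (4S,5R,8R,9S,10R)-17-[(4-methoxybenzyl)oxy]labd-13-en-16,15-olid-19-oate, via alkylzinc iodide 21 (not isolated)
Conditions: Zn dust (activated), LiCl, THF, 40 °C; then 20, Pd2(dba)3 (2.5 mol %), SPhos, THF–NMP, rt → 40 °C
Reagents that add atoms: zinc, [Zn] (in 21 only)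
Why: Zinc insertion gives an ester-tolerant primary alkylzinc iodide that undergoes Negishi sp3–sp2 coupling with the α-bromobutenolide (an α-halo-enone-type electrophile), joining C12 to C13 and bringing in the butenolide with its C13=C14 bond in place.

Step 16
Reactants: 22 protected butenolide
Product: 23 (4S,5R,8R,9S,10R)-17-hydroxylabd-13-en-16,15-olid-19-oic acid (target)
Conditions: CF3CO2H–CH2Cl2 (1:3), anisole, 0 °C → rt; then aq. NaHCO3/MeOH, rt; acidify to pH 3
Reagents that add atoms: none
Why: Acidolysis cleaves the tert-butyl ester by loss of isobutene, independent of the steric shielding of C19, and the PMB ether by ionisation with anisole as cation trap, while butenolide, acid and stereocentres are stable to acid.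

**Compound list**
1 | 3-[(tert-butyldimethylsilyl)oxy]propanal | O=CCCO[Si](C)(C)C(C)(C)C | starting material
2 | ethyl (2E)-5-[(tert-butyldimethylsilyl)oxy]-2-methylpent-2-enoate | CCOC(=O)/C(C)=C/CCO[Si](C)(C)C(C)(C)C | intermediate
3 | (2E)-5-[(tert-butyldimethylsilyl)oxy]-2-methylpent-2-en-1-ol | OC/C(C)=C/CCO[Si](C)(C)C(C)(C)C | intermediate
4 | hex-5-ynoic acid | OC(=O)CCCC#C | starting material
5 | (2E)-5-[(tert-butyldimethylsilyl)oxy]-2-methylpent-2-en-1-yl hex-5-ynoate | C#CCCCC(=O)OC/C(C)=C/CCO[Si](C)(C)C(C)(C)C | intermediate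
6 | E(O)-boron ketene acetal of 5 carrying the (4S,5S)-1,3-bis{[3,5-bis(trifluoromethyl)phenyl]sulfonyl}-4,5-diphenyl-1,3,2-diazaborolidin-2-yl group on oxygen (C7 chain trans to O–B) | C#CCC/C=C(\OC/C(C)=C/CCO[Si](C)(C)C(C)(C)C)OB1N(S(=O)(=O)c2cc(cc(c2)C(F)(F)F)C(F)(F)F)[C@@H](c2ccccc2)[C@H](c2ccccc2)N1S(=O)(=O)c1cc(cc(c1)C(F)(F)F)C(F)(F)F | intermediate (not isolated)
7 | acyloxyborane, the same diazaborolidin-2-yl ester of acid 8 | O=C(OB1N(S(=O)(=O)c2cc(cc(c2)C(F)(F)F)C(F)(F)F)[C@@H](c2ccccc2)[C@H](c2ccccc2)N1S(=O)(=O)c1cc(cc(c1)C(F)(F)F)C(F)(F)F)[C@H](CCC#C)[C@H](CCO[Si](C)(C)C(C)(C)C)C(C)=C | intermediate (not isolated)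
8 | (2R,3S)-2-(but-3-yn-1-yl)-3-{2-[(tert-butyldimethylsilyl)oxy]ethyl}-4-methylpent-4-enoic acid | OC(=O)[C@H](CCC#C)[C@H](CCO[Si](C)(C)C(C)(C)C)C(C)=C | intermediate
9 | (2R,3S)-2-(but-3-yn-1-yl)-3-{2-[(tert-butyldimethylsilyl)oxy]ethyl}-4-methylpent-4-en-1-ol | OC[C@H](CCC#C)[C@H](CCO[Si](C)(C)C(C)(C)C)C(C)=C | intermediate
10 | 1-({[(2R,3S)-2-(but-3-yn-1-yl)-3-{2-[(tert-butyldimethylsilyl)oxy]ethyl}-4-methylpent-4-en-1-yl]oxy}methyl)-4-methoxybenzene | COc1ccc(COC[C@H](CCC#C)[C@H](CCO[Si](C)(C)C(C)(C)C)C(C)=C)cc1 | intermediate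
11 | tert-butyl (6R,7S)-7-{2-[(tert-butyldimethylsilyl)oxy]ethyl}-6-{[(4-methoxybenzyl)oxy]methyl}-8-methylnon-8-en-2-ynoate | COc1ccc(COC[C@H](CCC#CC(=O)OC(C)(C)C)[C@H](CCO[Si](C)(C)C(C)(C)C)C(C)=C)cc1 | intermediate
12 | tert-butyl (2E,6R,7S)-7-{2-[(tert-butyldimethylsilyl)oxy]ethyl}-6-{[(4-methoxybenzyl)oxy]methyl}-8-methyl-2-(tributylstannyl)nona-2,8-dienoate | COc1ccc(COC[C@H](CC/C=C(/[Sn](CCCC)(CCCC)CCCC)C(=O)OC(C)(C)C)[C@H](CCO[Si](C)(C)C(C)(C)C)C(C)=C)cc1 | intermediate (not isolated)
13 | tert-butyl (2E,6R,7S)-7-{2-[(tert-butyldimethylsilyl)oxy]ethyl}-2-iodo-6-{[(4-methoxybenzyl)oxy]methyl}-8-methylnona-2,8-dienoate | COc1ccc(COC[C@H](CC/C=C(/I)C(=O)OC(C)(C)C)[C@H](CCO[Si](C)(C)C(C)(C)C)C(C)=C)cc1 | intermediate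
14 | tert-butyl (2Z,6R,7S)-2-ethenyl-7-{2-[(tert-butyldimethylsilyl)oxy]ethyl}-6-{[(4-methoxybenzyl)oxy]methyl}-8-methylnona-2,8-dienoate | COc1ccc(COC[C@H](CC/C=C(/C=C)C(=O)OC(C)(C)C)[C@H](CCO[Si](C)(C)C(C)(C)C)C(C)=C)cc1 | intermediate
15 | tert-butyl (5R,8R,9S,10R)-12-[(tert-butyldimethylsilyl)oxy]-17-[(4-methoxybenzyl)oxy]-13,14,15,16,18-pentanorlabd-3-en-19-oate | C[C@]12CCC=C(C(=O)OC(C)(C)C)[C@@H]1CC[C@@H](COCc1ccc(OC)cc1)[C@@H]2CCO[Si](C)(C)C(C)(C)C | intermediate
16 | tert-butyl 12-[(tert-butyldimethylsilyl)oxy]-17-[(4-methoxybenzyl)oxy]-13,14,15,16,18-pentanorlabdan-19-oate (5α-H, 8β-H, 9α-H, 10β-CH3; C4 epimers) | C[C@]12CCCC(C(=O)OC(C)(C)C)[C@@H]1CC[C@@H](COCc1ccc(OC)cc1)[C@@H]2CCO[Si](C)(C)C(C)(C)C | intermediate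
17 | tert-butyl (4S,5R,8R,9S,10R)-12-[(tert-butyldimethylsilyl)oxy]-17-[(4-methoxybenzyl)oxy]-13,14,15,16-tetranorlabdan-19-oate | C[C@]12CCC[C@](C)(C(=O)OC(C)(C)C)[C@@H]1CC[C@@H](COCc1ccc(OC)cc1)[C@@H]2CCO[Si](C)(C)C(C)(C)C | intermediate
18 | tert-butyl (4S,5R,8R,9S,10R)-12-hydroxy-17-[(4-methoxybenzyl)oxy]-13,14,15,16-tetranorlabdan-19-oate | C[C@]12CCC[C@](C)(C(=O)OC(C)(C)C)[C@@H]1CC[C@@H](COCc1ccc(OC)cc1)[C@@H]2CCO | intermediate
19 | tert-butyl (4S,5R,8R,9S,10R)-12-iodo-17-[(4-methoxybenzyl)oxy]-13,14,15,16-tetranorlabdan-19-oate | C[C@]12CCC[C@](C)(C(=O)OC(C)(C)C)[C@@H]1CC[C@@H](COCc1ccc(OC)cc1)[C@@H]2CCI | intermediate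
20 | 3-bromofuran-2(5H)-one | O=C1OCC=C1Br | starting material
21 | alkylzinc iodide from 19 (C12–ZnI) | C[C@]12CCC[C@](C)(C(=O)OC(C)(C)C)[C@@H]1CC[C@@H](COCc1ccc(OC)cc1)[C@@H]2CC[Zn]I | intermediate (not isolated)
22 | tert-butyl (4S,5R,8R,9S,10R)-17-[(4-methoxybenzyl)oxy]labd-13-en-16,15-olid-19-oate | C[C@]12CCC[C@](C)(C(=O)OC(C)(C)C)[C@@H]1CC[C@@H](COCc1ccc(OC)cc1)[C@@H]2CCC1=CCOC1=O | intermediate
23 | (4S,5R,8R,9S,10R)-17-hydroxylabd-13-en-16,15-olid-19-oic acid (CNP0562063.1) | C[C@]12CCC[C@](C)(C(=O)O)[C@@H]1CC[C@@H](CO)[C@@H]2CCC1=CCOC1=O | target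

**Step count**
Total steps: 16. Longest linear sequence: 16 (1 → 23); 4 and 20 are commercial and enter directly.

**Steps most likely to fail**

Step 10. Neither partner is strongly activated, so the cycloaddition may need temperatures at which the tert-butyl dienoate loses isobutene or dimerises, and the preference for the trans-fused over the cis-fused transition state may be incomplete. The fallback carries C19 through the cycloaddition at the alcohol oxidation level: a diene that cannot dimerise as an acrylate or lose isobutene, with an sp3 substituent on C4 that cannot twist out of the diene plane. It sets out from 14. i-Bu2AlH (CH2Cl2, −78 °C) should give the dienyl alcohol F1. Heating F1 in dilute toluene with BHT at 180–200 °C should give the trans-fused allylic alcohol F2. MnO2 should oxidise F2 to the enal F3, and NaClO2/NaH2PO4/2-methyl-2-butene (Pinnick oxidation) should give the enoic acid F4. Boc2O/DMAP/t-BuOH then re-forms the tert-butyl ester, and the route is rejoined at 15.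

Step 4. The boron enolate may form with incomplete E(O) geometry or rearrange with incomplete facial control, and the boron halide may engage the terminal alkyne, so the acid could be obtained with eroded diastereo- or enantiopurity. The fallback replaces reagent control by the classical silyl variant plus resolution and sets out from 5. LiN(i-Pr)2 (2.3 equiv) and Me3SiCl in THF at −78 °C should give the C-silylated silyl ketene acetal F5, which rearranges on warming to the silyl ester F6. K2CO3/MeOH should remove both trimethylsilyl groups to give the racemic anti acid F7. Crystallisation with 1-phenylethylamine (as a single enantiomer, whichever gives the less soluble salt of the wanted acid) should give the diastereomerically pure ammonium salt F8, and acidification returns the route to 8.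

Step 15. Zinc insertion into the neopentyl-flanked iodide may be slow, and the alkylpalladium intermediate may undergo β-hydride elimination or protonolysis faster than coupling with the base-sensitive bromobutenolide. The fallback builds the butenolide ring on the side chain instead of coupling it and sets out from 19. Alkylation of the sodium salt of allyl (diethoxyphosphoryl)acetate (NaH, DMF, 50 °C) should give the phosphonate F9. Horner–Wadsworth–Emmons methylenation with aqueous formaldehyde/K2CO3 should give the allyl 2-alkylacrylate F10. Ring-closing metathesis with the second-generation Grubbs catalyst (CH2Cl2, 40 °C) should close the butenolide and return the route to 22.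

**Further compounds**
F1 | step 10 | (2Z,6R,7S)-2-ethenyl-7-{2-[(tert-butyldimethylsilyl)oxy]ethyl}-6-{[(4-methoxybenzyl)oxy]methyl}-8-methylnona-2,8-dien-1-ol | COc1ccc(COC[C@H](CC/C=C(/C=C)CO)[C@H](CCO[Si](C)(C)C(C)(C)C)C(C)=C)cc1
F2 | step 10 | (5R,8R,9S,10R)-12-[(tert-butyldimethylsilyl)oxy]-17-[(4-methoxybenzyl)oxy]-13,14,15,16,18-pentanorlabd-3-en-19-ol | C[C@]12CCC=C(CO)[C@@H]1CC[C@@H](COCc1ccc(OC)cc1)[C@@H]2CCO[Si](C)(C)C(C)(C)C
F3 | step 10 | (5R,8R,9S,10R)-12-[(tert-butyldimethylsilyl)oxy]-17-[(4-methoxybenzyl)oxy]-13,14,15,16,18-pentanorlabd-3-en-19-al | C[C@]12CCC=C(C=O)[C@@H]1CC[C@@H](COCc1ccc(OC)cc1)[C@@H]2CCO[Si](C)(C)C(C)(C)C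
F4 | step 10 | (5R,8R,9S,10R)-12-[(tert-butyldimethylsilyl)oxy]-17-[(4-methoxybenzyl)oxy]-13,14,15,16,18-pentanorlabd-3-en-19-oic acid | C[C@]12CCC=C(C(O)=O)[C@@H]1CC[C@@H](COCc1ccc(OC)cc1)[C@@H]2CCO[Si](C)(C)C(C)(C)C
F5 | step 4 | trimethylsilyl ketene acetal of 5 with C-trimethylsilylated alkyne (C7 chain trans to O–Si) | C[Si](C)(C)C#CCC/C=C(\OC/C(C)=C/CCO[Si](C)(C)C(C)(C)C)O[Si](C)(C)C
F6 | step 4 | trimethylsilyl rac-(2R*,3S*)-3-{2-[(tert-butyldimethylsilyl)oxy]ethyl}-4-methyl-2-[4-(trimethylsilyl)but-3-yn-1-yl]pent-4-enoate (racemate, one enantiomer drawn) | C[Si](C)(C)OC(=O)[C@H](CCC#C[Si](C)(C)C)[C@H](CCO[Si](C)(C)C(C)(C)C)C(C)=C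
F7 | step 4 | rac-(2R*,3S*)-2-(but-3-yn-1-yl)-3-{2-[(tert-butyldimethylsilyl)oxy]ethyl}-4-methylpent-4-enoic acid (racemate, one enantiomer drawn) | OC(=O)[C@H](CCC#C)[C@H](CCO[Si](C)(C)C(C)(C)C)C(C)=C
F8 | step 4 | 1-phenylethylammonium (2R,3S)-2-(but-3-yn-1-yl)-3-{2-[(tert-butyldimethylsilyl)oxy]ethyl}-4-methylpent-4-enoate (the cation, one enantiomer, is drawn without its configuration) | CC([NH3+])c1ccccc1.[O-]C(=O)[C@H](CCC#C)[C@H](CCO[Si](C)(C)C(C)(C)C)C(C)=C
F9 | step 15 | allyl 2-(diethoxyphosphoryl) ester homologue of 19: C12 bonded to the α-carbon of allyl (diethoxyphosphoryl)acetate (epimers at that carbon) | C[C@]12CCC[C@](C)(C(=O)OC(C)(C)C)[C@@H]1CC[C@@H](COCc1ccc(OC)cc1)[C@@H]2CCC(C(=O)OCC=C)P(=O)(OCC)OCC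
F10 | step 15 | allyl 2-methylidene ester: C12 bonded to C13 of an allyl acrylate (C13=CH2, C16 allyl ester) | C[C@]12CCC[C@](C)(C(=O)OC(C)(C)C)[C@@H]1CC[C@@H](COCc1ccc(OC)cc1)[C@@H]2CCC(=C)C(=O)OCC=C
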